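At late times the runs hide where the starting complex went: at 10.0 h the birch flask shows 3.5 % of it and 43.4 % of the complex with two exchanged, so 53.1 % of the charge sits in neither read form, and you have to go back to the first rows of the runs below.

| flask | starting complex | incoming ligand | protic impurity | remark | time |
|---|---|---|---|---|---|
| maple | 0.084 M | 0.21 M | 0.042 M | run made earlier |  |
| oak | 0.056 M | 0.21 M | 0.042 M | run made earlier |  |
| alder | 0.13 M | 0.21 M | 0.042 M | run made earlier |  |
| birch | 0.084 M | 0.42 M | 0.042 M | run made earlier |  |
| alpha | 0.084 M | 0.210 M | 0.0420 M | everything together in a closed stirred flask, run for 10 h | 10 h |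
| zeta | 0.084 M | 0.210 M (fed, over 10.0 h) | 0.0420 M | all but incoming ligand at the start; incoming ligand goes in evenly over 10.0 h, the run ends at 10 h | 10 h |
| gamma | 0.084 M | 0.210 M | 0.0420 M | a single well-mixed tank run continuously and read at steady state, 30.0 h in it on average |  |
| theta | 0.084 M | 0.210 M | 0.0420 M | a single well-mixed tank run continuously and read at steady state, 10 h in it on average |  |

| run | time / h | complex with two exchanged / % | starting complex / % |
|---|---|---|---|
| maple | 1.50 | 1.6 | 62.5 |
| maple | 3.00 | 5.3 | 40.6 |
| maple | 5.00 | 11.5 | 25.5 |
| maple | 6.00 | 12.7 | 21.0 |
| oak | 1.33 | 1.6 | 63.8 |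
| oak | 4.00 | 8.5 | 29.7 |
| oak | 6.00 | 15.0 | 17.4 |
| oak | 10.0 | 24.0 | 7.9 |
| alder | 1.33 | 1.5 | 66.7 |
| alder | 4.00 | 6.9 | 36.8 |
| alder | 6.00 | 11.0 | 26.8 |
| alder | 10.0 | 17.3 | 16.9 |
| birch | 1.33 | 5.3 | 49.3 |
| birch | 4.00 | 22.4 | 15.8 |
| birch | 6.00 | 33.0 | 7.3 |
| birch | 10.0 | 43.4 | 3.5 |

(readings scatter by 0.5 percentage points)

- the stated concentrations are those of everything mixed, before any reaction; amounts are the same in each set-up
- the earlier runs were read with a standard deviation of 0.5 percentage points
- the feed brings no volume worth counting
- the earlier runs were made in a closed, stirred flask

- order of the set-ups by the amount of complex with two exchanged at the outlet or at the end, in percent of the starting complex put in, highest first (alpha / zeta / gamma / theta)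
- amount of complex with two exchanged at the outlet or at the end, in percent of the starting complex put in, alpha
- amount of complex with two exchanged at the outlet or at the end, in percent of the starting complex put in, zeta
- amount of complex with two exchanged at the outlet or at the end, in percent of the starting complex put in, gamma
- amount of complex with two exchanged at the outlet or at the end, in percent of the starting complex put in, theta

Read the first row of maple against that of birch, which has twice the incoming ligand. Taken as an average first-order rate, the starting complex goes at 0.313 h⁻¹ in maple and 0.532 h⁻¹ in birch. So the extra ligand added 0.218 h⁻¹, and the rate left over at no ligand is 0.0949 h⁻¹, a path that does without ligand and for which the protic impurity, the same in all these runs, is your candidate. Now read oak against alder: their first rows give 0.338 h⁻¹ and 0.304 h⁻¹ from charges of 0.056 M and 0.13 M, so each path looks pseudo-first-order in starting complex.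

Divide one path by the other and the complex drops out: the split, the ligand-free rate of loss of starting complex over its rate with ligand, reads 0.435 early in the runs with a charge of 0.21 M of ligand, with the scatter of the readings on it, and it moves along a run as ligand and impurity are both used, growing as free ligand falls only while the impurity is held fixed. In zeta, 1.98 h into the feed, 0.0416 M of ligand has gone in, so, taking the impurity as in those early readings and the ligand as fed, I reckon a split of about 2.19, higher than at the full charge, and I expect zeta to end below alpha.

The forecast gives gamma > alpha > theta > zeta, with 21 % for alpha, 9 % for zeta, 32 % for gamma and 18 % for theta, allowing for “some unexplained loss or reversal, possibly involving the impurity”.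

    starting complex + incoming ligand ⇌ leaving ligand + complex with one exchanged (K = 3.40, k = 2.80 × 10⁻⁴ L mol⁻¹ s⁻¹)
    complex with one exchanged + incoming ligand ⇌ leaving ligand + complex with two exchanged (K = 0.610, k = 1.40 × 10⁻⁴ L mol⁻¹ s⁻¹)
    protic impurity + starting complex → quenched substrate (k = 9.70 × 10⁻⁴ L mol⁻¹ s⁻¹)

The flasks give gamma > alpha > theta > zeta, with 20.9 % in alpha, 8.35 % in zeta, 24.5 % in gamma and 16.2 % in theta, and at 10.0 h zeta holds more quenched substrate than alpha, 39.9 % against 31.8 %. In zeta at 1.98 h the impurity loss over the forward ligand step alone stands at 2.3, beside the 2.19 reckoned. In the neighbour like zeta with 0.21 M of starting complex, the reckoned split, taken for that one moment of the feed with the impurity as in the early readings, gives a share of 68.7 % of the complex then being used on the quench path, while the whole impurity charge is 20.0 % of the complex, and at 10.0 h that flask holds 19.9 % quenched substrate, 0.740 % of its impurity charge and 5.83 % of the complex with two exchanged.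

The runs were generated by integration for an exercise; scatter was added.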